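The route rests on closing the cyclohexane between C1 (the carboxyl-bearing carbon) and C2 (the chain-bearing carbon beside the quaternary C3). The two chain carbons on C2 are read as a masked vinyl group, so that C1–C2 becomes the bond of an aldehyde α-allylation. The precursor is an open chain, (7Z)-6,6-dimethyl-9-(trimethylsilyl)non-7-enal, with C1 as the aldehyde α-carbon and C2 as the allylsilane γ-carbon. One enantioselective SOMO-organocatalytic cyclisation closes the ring and sets the trans C1/C2 pair. Hydroboration/Suzuki coupling then extends the vinyl group, a palladium-catalysed asymmetric phenol O-allylation creates the tertiary ether carbon, and ring-closing metathesis closes the 2H-chromene.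

Key step: step 5

Remark: the ligand in step 13 is chosen by analogy with phenol O-alkylations of trisubstituted allyl carbonates; the enantiomer to be used is fixed by the sense of induction in a model reaction.

Step 1
Reactants: 1 2-methylpropanenitrile (isobutyronitrile); 2 2-(4-bromobutyl)-1,3-dioxolane
Product: 4 6-(1,3-dioxolan-2-yl)-2,2-dimethylhexanenitrile, via lithiated isobutyronitrile 3 (not isolated)
Conditions: LiN(i-Pr)2, THF, −78 °C; then 2, −78 °C to rt
Reagents that add atoms: none
Why: SN2 alkylation of the lithiated nitrile by the primary bromide should build the quaternary C3 with its two methyl groups; no stereocenter is formed.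

Step 2
Reactants: 4 6-(1,3-dioxolan-2-yl)-2,2-dimethylhexanenitrile
Product: 6 6-(1,3-dioxolan-2-yl)-2,2-dimethylhexanal, via N-aluminio aldimine 5 (not isolated)
Conditions: i-Bu2AlH (1.2 equiv), CH2Cl2, −78 to 0 °C; then aq. citric acid, 0 °C
Reagents that add atoms: water, O
Why: Partial hydride reduction of the nitrile should stop at the N-aluminio aldimine, which mild acid hydrolyses to the aldehyde (future C2) while the dioxolane survives.

Step 3
Reactants: 6 6-(1,3-dioxolan-2-yl)-2,2-dimethylhexanal; 7 methyltriphenylphosphonium bromide; 8 (iodomethyl)trimethylsilane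
Product: 12 {(2Z)-8-(1,3-dioxolan-2-yl)-4,4-dimethyloct-2-en-1-yl}trimethylsilane, via methylenetriphenylphosphorane 9 (not isolated), via silylethylphosphonium iodide 10 (not isolated), via silylethylidene ylide 11 (not isolated)
Conditions: 7, n-BuLi, THF, 0 °C; 8, rt; n-BuLi, −78 °C; then 6, −78 °C to rt
Reagents that add atoms: none
Why: One-pot Wittig allylsilane synthesis: the ylide is alkylated by the silylmethyl iodide, deprotonated again, and the non-stabilised β-silyl ylide should olefinate the non-enolisable aldehyde mainly to the Z allylsilane (either geometry leads to the same vinyl group later).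

Step 4
Reactants: 12 {(2Z)-8-(1,3-dioxolan-2-yl)-4,4-dimethyloct-2-en-1-yl}trimethylsilane
Product: 13 (7Z)-6,6-dimethyl-9-(trimethylsilyl)non-7-enal
Conditions: AcOH/H2O/THF (3:1:1), 45 °C
Reagents that add atoms: water, O
Why: Acid-catalysed acetal hydrolysis under conditions too mild for protodesilylation of the allylsilane should free the aldehyde whose α-carbon is C1.

Step 5
Reactants: 13 (7Z)-6,6-dimethyl-9-(trimethylsilyl)non-7-enal
Product: 14 (1S,2R)-2-ethenyl-3,3-dimethylcyclohexane-1-carbaldehyde
Conditions: (2R,5R)-5-benzyl-2-tert-butyl-3-methylimidazolidin-4-one·CF3CO2H (20 mol%), (NH4)2Ce(NO3)6 (2.5 equiv), NaHCO3, H2O, acetone, −20 °C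
Reagents that add atoms: none
Why: The aldehyde condenses with the imidazolidinone to an enamine that tetravalent cerium oxidises to a 3π-electron radical cation; its electrophilic C1 radical adds to the allylsilane terminus C2, a second one-electron oxidation gives the β-silyl cation, loss of the silyl group leaves the vinyl group, and hydrolysis releases the aldehyde and the catalyst. The closest known reaction type is the enantioselective intramolecular α-allylation of aldehydes by SOMO organocatalysis, which forms five- to seven-membered carbocycles. The cyclohexane closes in the 6-exo-trig mode. C1 is set by the catalyst: in the (2R,5R) catalyst the benzyl group covers the Si face of the E-configured radical cation, so C2 bonds to the Re face and C1 becomes S; C2 is set by a chair-like transition state with the allyl arm pseudo-equatorial, which should give the trans (2R) arrangement. The step needs 6-exo over 7-endo closure, secured by β-silicon stabilisation of the radical and cation formed on exo attack, and trans over cis closure, secured by the equatorial preference; any cis isomer is to be removed by chromatography here, before C1 can epimerise, because its epimerisation would give the enantiomer.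

Step 6
Reactants: 14 (1S,2R)-2-ethenyl-3,3-dimethylcyclohexane-1-carbaldehyde
Product: 15 (1S,2R)-2-ethenyl-3,3-dimethylcyclohexane-1-carboxylic acid
Conditions: NaClO2, NaH2PO4, 2-methylbut-2-ene, t-BuOH/H2O, 0 °C to rt
Reagents that add atoms: sodium chlorite, [Na+].[O-]Cl=O
Why: Pinnick oxidation should convert the aldehyde to the acid without touching the vinyl group (hypochlorous acid is scavenged) and without epimerising C1, which already holds the more stable trans configuration.

Step 7
Reactants: 15 (1S,2R)-2-ethenyl-3,3-dimethylcyclohexane-1-carboxylic acid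
Product: 16 methyl (1S,2R)-2-ethenyl-3,3-dimethylcyclohexane-1-carboxylate
Conditions: MeI, K2CO3, DMF, rt
Reagents that add atoms: iodomethane, CI
Why: SN2 O-methylation of the carboxylate masks the acid for the borane and palladium steps that follow.

Step 8
Reactants: 17 but-2-yn-1-ol
Product: 19 (2Z)-3-iodobut-2-en-1-ol, via cyclic vinylalanate 18 (not isolated)
Conditions: NaAlH2(OCH2CH2OCH3)2, THF, 0 °C to rt; then I2, −78 to 0 °C
Reagents that add atoms: iodine, II
Why: Hydroxyl-directed trans-hydroalumination of the propargylic alcohol followed by iodinolysis of the vinyl–aluminium bond with retention should give the Z vinyl iodide.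

Step 9
Reactants: 16 methyl (1S,2R)-2-ethenyl-3,3-dimethylcyclohexane-1-carboxylate; 19 (2Z)-3-iodobut-2-en-1-ol
Product: 21 methyl (1S,2R)-2-[(3Z)-5-hydroxy-3-methylpent-3-en-1-yl]-3,3-dimethylcyclohexane-1-carboxylate, via B-alkyl-9-BBN 20 (not isolated)
Conditions: 9-BBN dimer, THF, rt to 50 °C; then 19, Pd(dppf)Cl2 (5 mol%), AsPh3, Cs2CO3, DMF/H2O, rt
Reagents that add atoms: none
Why: Anti-Markovnikov hydroboration of the vinyl group and B-alkyl Suzuki–Miyaura coupling with retention of the vinyl iodide geometry should turn the vinyl carbons into the two saturated chain carbons and attach the Z allylic alcohol; the ring stereocenters are not touched.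

Step 10
Reactants: 21 methyl (1S,2R)-2-[(3Z)-5-hydroxy-3-methylpent-3-en-1-yl]-3,3-dimethylcyclohexane-1-carboxylate
Product: 22 methyl (1S,2R)-2-{(3Z)-5-[(methoxycarbonyl)oxy]-3-methylpent-3-en-1-yl}-3,3-dimethylcyclohexane-1-carboxylate
Conditions: ClCO2Me, pyridine, CH2Cl2, 0 °C
Reagents that add atoms: methyl chloroformate, COC(=O)Cl
Why: Acylation of the primary allylic alcohol gives the methyl carbonate needed as the ionisable group for the allylic substitution.

Step 11
Reactants: 23 2,6-dihydroxy-4-methylbenzaldehyde (atranol)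
Product: 24 2-[(tert-butyldimethylsilyl)oxy]-6-hydroxy-4-methylbenzaldehyde
Conditions: TBSCl (1.0 equiv), imidazole, DMF, 0 °C
Reagents that add atoms: tert-butyldimethylsilyl chloride, CC(C)(C)[Si](C)(C)Cl
Why: Mono-silylation of the symmetrical diphenol should stop after one hydroxyl, because the remaining one is deactivated by its hydrogen bond to the aldehyde.

Step 12
Reactants: 24 2-[(tert-butyldimethylsilyl)oxy]-6-hydroxy-4-methylbenzaldehyde
Product: 26 3-[(tert-butyldimethylsilyl)oxy]-2-ethenyl-5-methylphenol, via β-hydroxysilane 25 (not isolated)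
Conditions: Me3SiCH2MgCl (2.5 equiv), THF, 0 °C to rt; then AcOH, 0 °C to rt
Reagents that add atoms: (trimethylsilyl)methylmagnesium chloride, C[Si](C)(C)C[Mg]Cl
Why: Peterson olefination: the first equivalent of the Grignard reagent deprotonates the phenol, the second adds to the aldehyde, and acid-promoted anti-elimination of trimethylsilanol from the electron-rich benzylic β-hydroxysilane should give the 2-vinylphenol needed for the later metathesis; the carbinol stereocenter of the racemic intermediate is lost in the elimination.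

Step 13
Reactants: 22 methyl (1S,2R)-2-{(3Z)-5-[(methoxycarbonyl)oxy]-3-methylpent-3-en-1-yl}-3,3-dimethylcyclohexane-1-carboxylate; 26 3-[(tert-butyldimethylsilyl)oxy]-2-ethenyl-5-methylphenol
Product: 27 methyl (1S,2R)-2-[(3R)-3-{3-[(tert-butyldimethylsilyl)oxy]-2-ethenyl-5-methylphenoxy}-3-methylpent-4-en-1-yl]-3,3-dimethylcyclohexane-1-carboxylate
Conditions: Pd2(dba)3·CHCl3 (2.5 mol%), DACH-phenyl Trost ligand (7.5 mol%) of the handedness that delivers the (3R) ether, CH2Cl2, rt
Reagents that add atoms: none
Why: Trost asymmetric allylic alkylation: zerovalent palladium ionises the carbonate, the released methoxide deprotonates the phenol, and the phenoxide should attack the more substituted terminus of the π-allyl complex inside the chiral ligand pocket, which sets the (R) tertiary ether carbon under catalyst control (its epimer would be a separable diastereomer).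

Step 14
Reactants: 27 methyl (1S,2R)-2-[(3R)-3-{3-[(tert-butyldimethylsilyl)oxy]-2-ethenyl-5-methylphenoxy}-3-methylpent-4-en-1-yl]-3,3-dimethylcyclohexane-1-carboxylate
Product: 28 methyl (1S,2R)-2-{2-[(2R)-5-[(tert-butyldimethylsilyl)oxy]-2,7-dimethyl-2H-chromen-2-yl]ethyl}-3,3-dimethylcyclohexane-1-carboxylate
Conditions: second-generation Grubbs catalyst RuCl2(=CHPh)(PCy3)(H2IMes) (5 mol%), CH2Cl2, 40 °C
Reagents that add atoms: none
Why: Ring-closing olefin metathesis between the styrene and the vinyl group on the quaternary carbon should close the six-membered 2H-chromene with loss of ethene; no stereocenter is touched.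

Step 15
Reactants: 28 methyl (1S,2R)-2-{2-[(2R)-5-[(tert-butyldimethylsilyl)oxy]-2,7-dimethyl-2H-chromen-2-yl]ethyl}-3,3-dimethylcyclohexane-1-carboxylate
Product: 29 (1S,2R)-2-{2-[(2R)-5-hydroxy-2,7-dimethyl-2H-chromen-2-yl]ethyl}-3,3-dimethylcyclohexane-1-carboxylic acid
Conditions: LiOH·H2O, THF/MeOH/H2O, 60 °C; then aq. HCl to pH 3
Reagents that add atoms: lithium hydroxide, [Li+].[OH-]
Why: Saponification of the methyl ester and basic cleavage of the aryl silyl ether should occur together; C1 can only equilibrate towards the trans diequatorial acid that is wanted.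

Compound list
1 | 2-methylpropanenitrile (isobutyronitrile) | CC(C)C#N | starting material
2 | 2-(4-bromobutyl)-1,3-dioxolane | BrCCCCC1OCCO1 | starting material
3 | lithiated isobutyronitrile (N-lithio ketenimine form) | CC(C)=C=N[Li] | intermediate
4 | 6-(1,3-dioxolan-2-yl)-2,2-dimethylhexanenitrile | CC(C)(CCCCC1OCCO1)C#N | intermediate
5 | N-(diisobutylaluminio) aldimine of 6 | CC(C)C[Al](CC(C)C)N=CC(C)(C)CCCCC1OCCO1 | intermediate
6 | 6-(1,3-dioxolan-2-yl)-2,2-dimethylhexanal | O=CC(C)(C)CCCCC1OCCO1 | intermediate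
7 | methyltriphenylphosphonium bromide | [Br-].C[P+](c1ccccc1)(c1ccccc1)c1ccccc1 | starting material
8 | (iodomethyl)trimethylsilane | C[Si](C)(C)CI | starting material
9 | methylenetriphenylphosphorane | C=P(c1ccccc1)(c1ccccc1)c1ccccc1 | intermediate
10 | triphenyl[2-(trimethylsilyl)ethyl]phosphonium iodide | [I-].C[Si](C)(C)CC[P+](c1ccccc1)(c1ccccc1)c1ccccc1 | intermediate
11 | triphenyl[2-(trimethylsilyl)ethylidene]phosphorane | C[Si](C)(C)CC=P(c1ccccc1)(c1ccccc1)c1ccccc1 | intermediate
12 | {(2Z)-8-(1,3-dioxolan-2-yl)-4,4-dimethyloct-2-en-1-yl}trimethylsilane | C[Si](C)(C)C/C=C\C(C)(C)CCCCC1OCCO1 | intermediate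
13 | (7Z)-6,6-dimethyl-9-(trimethylsilyl)non-7-enal | O=CCCCCC(C)(C)/C=C\C[Si](C)(C)C | intermediate
14 | (1S,2R)-2-ethenyl-3,3-dimethylcyclohexane-1-carbaldehyde | C=C[C@@H]1[C@@H](C=O)CCCC1(C)C | intermediate
15 | (1S,2R)-2-ethenyl-3,3-dimethylcyclohexane-1-carboxylic acid | C=C[C@@H]1[C@@H](C(=O)O)CCCC1(C)C | intermediate
16 | methyl (1S,2R)-2-ethenyl-3,3-dimethylcyclohexane-1-carboxylate | C=C[C@@H]1[C@@H](C(=O)OC)CCCC1(C)C | intermediate
17 | but-2-yn-1-ol | CC#CCO | starting material
18 | sodium cyclic vinylalanate from 17 | [Na+].CC1=CCO[Al-]1(OCCOC)OCCOC | intermediate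
19 | (2Z)-3-iodobut-2-en-1-ol | C/C(I)=C/CO | intermediate
20 | B-alkyl-9-borabicyclo[3.3.1]nonane from 16 | B1(C2CCCC1CCC2)CC[C@@H]1[C@@H](C(=O)OC)CCCC1(C)C | intermediate
21 | methyl (1S,2R)-2-[(3Z)-5-hydroxy-3-methylpent-3-en-1-yl]-3,3-dimethylcyclohexane-1-carboxylate | OC/C=C(C)\CC[C@@H]1[C@@H](C(=O)OC)CCCC1(C)C | intermediate
22 | methyl (1S,2R)-2-{(3Z)-5-[(methoxycarbonyl)oxy]-3-methylpent-3-en-1-yl}-3,3-dimethylcyclohexane-1-carboxylate | COC(=O)OC/C=C(C)\CC[C@@H]1[C@@H](C(=O)OC)CCCC1(C)C | intermediate
23 | 2,6-dihydroxy-4-methylbenzaldehyde (atranol) | Cc1cc(O)c(C=O)c(O)c1 | starting material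
24 | 2-[(tert-butyldimethylsilyl)oxy]-6-hydroxy-4-methylbenzaldehyde | Cc1cc(O)c(C=O)c(O[Si](C)(C)C(C)(C)C)c1 | intermediate
25 | racemic 3-[(tert-butyldimethylsilyl)oxy]-2-[1-hydroxy-2-(trimethylsilyl)ethyl]-5-methylphenol (β-hydroxysilane, present as its magnesium salt before the acid is added) | Cc1cc(O)c(C(O)C[Si](C)(C)C)c(O[Si](C)(C)C(C)(C)C)c1 | intermediate
26 | 3-[(tert-butyldimethylsilyl)oxy]-2-ethenyl-5-methylphenol | C=Cc1c(O)cc(C)cc1O[Si](C)(C)C(C)(C)C | intermediate
27 | methyl (1S,2R)-2-[(3R)-3-{3-[(tert-butyldimethylsilyl)oxy]-2-ethenyl-5-methylphenoxy}-3-methylpent-4-en-1-yl]-3,3-dimethylcyclohexane-1-carboxylate | C=C[C@@](C)(CC[C@@H]1[C@@H](C(=O)OC)CCCC1(C)C)Oc1cc(C)cc(O[Si](C)(C)C(C)(C)C)c1C=C | intermediate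
28 | methyl (1S,2R)-2-{2-[(2R)-5-[(tert-butyldimethylsilyl)oxy]-2,7-dimethyl-2H-chromen-2-yl]ethyl}-3,3-dimethylcyclohexane-1-carboxylate | Cc1cc(O[Si](C)(C)C(C)(C)C)c2c(c1)O[C@](C)(CC[C@@H]1[C@@H](C(=O)OC)CCCC1(C)C)C=C2 | intermediate
29 | (1S,2R)-2-{2-[(2R)-5-hydroxy-2,7-dimethyl-2H-chromen-2-yl]ethyl}-3,3-dimethylcyclohexane-1-carboxylic acid | Cc1cc(O)c2c(c1)O[C@](C)(CC[C@@H]1[C@@H](C(=O)O)CCCC1(C)C)C=C2 | target

Total step count: 15. Longest linear sequence: 12 steps (steps 1–7, 9, 10, 13, 14, 15); steps 8 and 11–12 are side branches.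

Steps most likely to fail

Step 5. The radical addition to the alkene terminus beside the quaternary carbon may be slow, so that nitrate trapping or over-oxidation of the radical cation competes. The trans selectivity of the ring closure may also be insufficient, which lowers the enantiomeric purity at C2 once cis material is removed. The fallback sets out from 6 and comes back at 14. Horner–Wadsworth–Emmons olefination of 6 (triethyl phosphonoacetate, NaH, THF) would give ethyl (2E)-8-(1,3-dioxolan-2-yl)-4,4-dimethyloct-2-enoate F1. Reduction with i-Bu2AlH would give (2E)-8-(1,3-dioxolan-2-yl)-4,4-dimethyloct-2-en-1-ol F2, and ClCO2Me/pyridine would give (2E)-8-(1,3-dioxolan-2-yl)-4,4-dimethyloct-2-en-1-yl methyl carbonate F3. Aqueous AcOH would free the aldehyde (2E)-4,4-dimethyl-9-oxonon-2-en-1-yl methyl carbonate F4. F4 would then be cyclised by an intramolecular Tsuji–Trost α-allylation under dual catalysis: pyrrolidine forms the enamine, and zerovalent palladium from Pd2(dba)3 with (R)-BINAP forms the π-allyl complex. Here the chiral ligand sets C2 directly at the allyl terminus and C1 settles trans, which gives 14.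

Step 13. Attack at the primary allyl terminus (linear ether), weak facial discrimination at the trisubstituted terminus, and re-ionisation of the tertiary aryl ether may lower regio- and enantioselectivity. The fallback sets out from 21 and comes back at 27. Sharpless asymmetric epoxidation of 21 (Ti(Oi-Pr)4, L-(+)-diethyl tartrate, t-BuOOH, 4 Å sieves) would give methyl (1S,2R)-2-{2-[(2R,3S)-3-(hydroxymethyl)-2-methyloxiran-2-yl]ethyl}-3,3-dimethylcyclohexane-1-carboxylate F5. I2/PPh3/imidazole would give methyl (1S,2R)-2-{2-[(2R,3R)-3-(iodomethyl)-2-methyloxiran-2-yl]ethyl}-3,3-dimethylcyclohexane-1-carboxylate F6. Reductive opening with Zn in EtOH would give methyl (1S,2R)-2-[(3R)-3-hydroxy-3-methylpent-4-en-1-yl]-3,3-dimethylcyclohexane-1-carboxylate F7, whose tertiary carbon keeps the configuration set by the epoxidation. Its potassium alkoxide (KN(SiMe3)2, THF) would displace one fluoride of 2,6-difluoro-4-methylbenzaldehyde (SNAr) to give methyl (1S,2R)-2-[(3R)-3-(3-fluoro-2-formyl-5-methylphenoxy)-3-methylpent-4-en-1-yl]-3,3-dimethylcyclohexane-1-carboxylate F8. 2-(Methylsulfonyl)ethanol/NaH would replace the second fluoride by hydroxyl, giving methyl (1S,2R)-2-[(3R)-3-(2-formyl-3-hydroxy-5-methylphenoxy)-3-methylpent-4-en-1-yl]-3,3-dimethylcyclohexane-1-carboxylate F9. TBSCl/imidazole would give methyl (1S,2R)-2-[(3R)-3-{3-[(tert-butyldimethylsilyl)oxy]-2-formyl-5-methylphenoxy}-3-methylpent-4-en-1-yl]-3,3-dimethylcyclohexane-1-carboxylate F10, and Wittig methylenation with methylenetriphenylphosphorane 9 (from 7 and KOt-Bu, THF) would give 27.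

Step 3. Olefination of the α-quaternary aldehyde by the bulky β-silyl ylide may be incomplete and give an alkene mixture. The fallback sets out from 6 and comes back at 12. Stork–Zhao olefination of 6 (Ph3P=CHI from (iodomethyl)triphenylphosphonium iodide and NaN(SiMe3)2, THF, −78 °C) would give 2-[(6Z)-7-iodo-5,5-dimethylhept-6-en-1-yl]-1,3-dioxolane F11. Kumada coupling with Me3SiCH2MgCl (Pd(PPh3)4, THF) would then give 12 with retention of the alkene geometry.

Further compounds
F1 | step 5 | ethyl (2E)-8-(1,3-dioxolan-2-yl)-4,4-dimethyloct-2-enoate | CCOC(=O)/C=C/C(C)(C)CCCCC1OCCO1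
F2 | step 5 | (2E)-8-(1,3-dioxolan-2-yl)-4,4-dimethyloct-2-en-1-ol | OC/C=C/C(C)(C)CCCCC1OCCO1
F3 | step 5 | (2E)-8-(1,3-dioxolan-2-yl)-4,4-dimethyloct-2-en-1-yl methyl carbonate | COC(=O)OC/C=C/C(C)(C)CCCCC1OCCO1
F4 | step 5 | (2E)-4,4-dimethyl-9-oxonon-2-en-1-yl methyl carbonate | COC(=O)OC/C=C/C(C)(C)CCCCC=O
F5 | step 13 | methyl (1S,2R)-2-{2-[(2R,3S)-3-(hydroxymethyl)-2-methyloxiran-2-yl]ethyl}-3,3-dimethylcyclohexane-1-carboxylate | OC[C@@H]1O[C@]1(C)CC[C@@H]1[C@@H](C(=O)OC)CCCC1(C)C
F6 | step 13 | methyl (1S,2R)-2-{2-[(2R,3R)-3-(iodomethyl)-2-methyloxiran-2-yl]ethyl}-3,3-dimethylcyclohexane-1-carboxylate | IC[C@@H]1O[C@]1(C)CC[C@@H]1[C@@H](C(=O)OC)CCCC1(C)C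
F7 | step 13 | methyl (1S,2R)-2-[(3R)-3-hydroxy-3-methylpent-4-en-1-yl]-3,3-dimethylcyclohexane-1-carboxylate | C=C[C@](C)(O)CC[C@@H]1[C@@H](C(=O)OC)CCCC1(C)C
F8 | step 13 | methyl (1S,2R)-2-[(3R)-3-(3-fluoro-2-formyl-5-methylphenoxy)-3-methylpent-4-en-1-yl]-3,3-dimethylcyclohexane-1-carboxylate | C=C[C@@](C)(CC[C@@H]1[C@@H](C(=O)OC)CCCC1(C)C)Oc1cc(C)cc(F)c1C=O
F9 | step 13 | methyl (1S,2R)-2-[(3R)-3-(2-formyl-3-hydroxy-5-methylphenoxy)-3-methylpent-4-en-1-yl]-3,3-dimethylcyclohexane-1-carboxylate | C=C[C@@](C)(CC[C@@H]1[C@@H](C(=O)OC)CCCC1(C)C)Oc1cc(C)cc(O)c1C=O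
F10 | step 13 | methyl (1S,2R)-2-[(3R)-3-{3-[(tert-butyldimethylsilyl)oxy]-2-formyl-5-methylphenoxy}-3-methylpent-4-en-1-yl]-3,3-dimethylcyclohexane-1-carboxylate | C=C[C@@](C)(CC[C@@H]1[C@@H](C(=O)OC)CCCC1(C)C)Oc1cc(C)cc(O[Si](C)(C)C(C)(C)C)c1C=O
F11 | step 3 | 2-[(6Z)-7-iodo-5,5-dimethylhept-6-en-1-yl]-1,3-dioxolane | I/C=C\C(C)(C)CCCCC1OCCO1
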